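The route cuts ring A at C9–C14, C15–C16 and C8–C17 (chain numbered C1, acid carbon, to C20, acetyl methyl), which opens rings A and B into one yne–ene–yne chain. A single cationic rhodium [2+2+2] cyclisation re-forms ring B, ring A and a temporary δ-lactone from the C7 carboxyl to the C19 oxygen. It exploits the cyclohexa-1,3-diene ring A, whose sp3 carbons C8 and C9 bear cis hydrogens, the trace of a Z-alkene joined to two alkynes. The precursor is the Z-enoate ester of (S)-hex-4-yn-2-ol carrying the terminal alkyne and a C10–C12 stereotriad; its allylic C10 centre directs the alkene face, is carried as the epimer and is inverted afterwards.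

Key step: step 12

Remark: atom numbers follow the target chain (C1 to C20); C7 of the lactols and methyl acetals is an anomeric mixture; (R)-H8-BINAP is assumed to be the ligand antipode that reinforces the substrate bias, its mirror image being used otherwise.

Step 1
Reactants: 1 (R)-4-benzyl-3-propionyloxazolidin-2-one; 2 propargyl bromide
Product: 4 (R)-4-benzyl-3-[(S)-2-methylpent-4-ynoyl]oxazolidin-2-one, via sodium Z-enolate 3 (not isolated)
Conditions: NaN(SiMe3)2, THF, −78 °C; then 2, −78 → −40 °C
Reagents that add atoms: none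
Why: Evans asymmetric alkylation, in which the chelated sodium Z-enolate is attacked on the face away from the benzyl group, should set C12 as S.

Step 2
Reactants: 4 (R)-4-benzyl-3-[(S)-2-methylpent-4-ynoyl]oxazolidin-2-one
Product: 5 (S)-2-methylpent-4-yn-1-ol
Conditions: LiBH4, MeOH (1 equiv), Et2O, 0 °C
Reagents that add atoms: none
Why: Reductive cleavage of the N-acyloxazolidinone by borohydride gives the primary alcohol without touching the α-stereocentre and frees the auxiliary.

Step 3
Reactants: 5 (S)-2-methylpent-4-yn-1-ol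
Product: 6 (S)-2-methylpent-4-ynal
Conditions: Dess–Martin periodinane, NaHCO3, CH2Cl2, 0 °C; used at once as a cold solution
Reagents that add atoms: none
Why: Dess–Martin oxidation under buffered, base-free conditions should give the volatile α-chiral aldehyde without epimerisation.

Step 4
Reactants: 6 (S)-2-methylpent-4-ynal; 1 (R)-4-benzyl-3-propionyloxazolidin-2-one
Product: 8 (R)-4-benzyl-3-[(2R,3S,4S)-3-hydroxy-2,4-dimethylhept-6-ynoyl]oxazolidin-2-one, via Z-dibutylboron enolate 7 (not isolated)
Conditions: 1, Bu2BOTf, i-Pr2NEt, CH2Cl2, 0 °C; then 6, −78 → 0 °C; pH 7 buffer, MeOH, H2O2, 0 °C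
Reagents that add atoms: none
Why: Evans syn aldol through a Zimmerman–Traxler chair: the auxiliary sets C10 and C11 (syn), and the anti-Felkin sense preferred by Z-enolates matches the aldehyde, so C11 and C12 come out anti.

Step 5
Reactants: 8 (R)-4-benzyl-3-[(2R,3S,4S)-3-hydroxy-2,4-dimethylhept-6-ynoyl]oxazolidin-2-one
Product: 9 (2R,3S,4S)-3-hydroxy-N-methoxy-N,2,4-trimethylhept-6-ynamide
Conditions: MeNHOMe·HCl, AlMe3, CH2Cl2, −20 → 0 °C
Reagents that add atoms: N,O-dimethylhydroxylamine hydrochloride, CNOC.Cl
Why: Weinreb transamidation by the aluminium amide, helped by the free β-hydroxyl, replaces the auxiliary without epimerising C10.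

Step 6
Reactants: 9 (2R,3S,4S)-3-hydroxy-N-methoxy-N,2,4-trimethylhept-6-ynamide
Product: 10 (2R,3S,4S)-N-methoxy-N,2,4-trimethyl-3-(triethylsilyloxy)hept-6-ynamide
Conditions: Et3SiOTf, 2,6-lutidine, CH2Cl2, −78 → 0 °C
Reagents that add atoms: triethylsilyl trifluoromethanesulfonate, CC[Si](CC)(CC)OS(=O)(=O)C(F)(F)F
Why: Silylation of the hindered secondary alcohol with a silyl triflate; the triethylsilyl group is chosen because it must later leave under mild acid from between two branched carbons.

Step 7
Reactants: 10 (2R,3S,4S)-N-methoxy-N,2,4-trimethyl-3-(triethylsilyloxy)hept-6-ynamide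
Product: 11 (2R,3S,4S)-2,4-dimethyl-3-(triethylsilyloxy)hept-6-ynal
Conditions: i-Bu2AlH, THF, −78 °C; aq. potassium sodium tartrate
Reagents that add atoms: none
Why: Hydride reduction of a Weinreb amide stops at the chelated tetrahedral intermediate and should give the aldehyde at −78 °C with C10 intact.

Step 8
Reactants: 12 propyne; 13 (S)-propylene oxide
Product: 15 (S)-hex-4-yn-2-ol, via 1-propynyllithium 14 (not isolated)
Conditions: n-BuLi, THF, −78 °C; BF3·OEt2, then 13, −78 °C
Reagents that add atoms: none
Why: BF3-promoted epoxide opening by a lithium acetylide (Yamaguchi alkynylation) occurs at the unsubstituted carbon, so the carbinol centre C19 keeps its S configuration.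

Step 9
Reactants: 15 (S)-hex-4-yn-2-ol; 16 bromoacetyl bromide
Product: 17 (S)-hex-4-yn-2-yl bromoacetate
Conditions: pyridine, CH2Cl2, 0 °C
Reagents that add atoms: none
Why: Acylation of the secondary alcohol by the acid bromide brings in C7 and C8 with the ester tether already in place.

Step 10
Reactants: 17 (S)-hex-4-yn-2-yl bromoacetate
Product: 18 (S)-hex-4-yn-2-yl 2-(diphenoxyphosphoryl)acetate
Conditions: (PhO)2P(O)H, Et3N, CH2Cl2, 0 °C → rt
Reagents that add atoms: diphenyl phosphite, O=[PH](Oc1ccccc1)Oc1ccccc1
Why: Michaelis–Becker P-alkylation of diphenyl phosphite by the α-bromo ester gives the diaryl (Ando-type) phosphonoacetate.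

Step 11
Reactants: 11 (2R,3S,4S)-2,4-dimethyl-3-(triethylsilyloxy)hept-6-ynal; 18 (S)-hex-4-yn-2-yl 2-(diphenoxyphosphoryl)acetate
Product: 20 (S)-hex-4-yn-2-yl (2Z,4S,5S,6S)-4,6-dimethyl-5-(triethylsilyloxy)non-2-en-8-ynoate, via sodium phosphonate 19 (not isolated)
Conditions: 18, NaH, THF, 0 °C; then 11, −78 → −20 °C
Reagents that add atoms: none
Why: Ando Z-selective Horner–Wadsworth–Emmons olefination: the electron-poor diaryl phosphonate eliminates fast from the kinetic adduct, which should give the Z C8=C9 enoate, and the weakly basic anion leaves C10 untouched.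

Step 12
Reactants: 20 (S)-hex-4-yn-2-yl (2Z,4S,5S,6S)-4,6-dimethyl-5-(triethylsilyloxy)non-2-en-8-ynoate
Product: 21 tricyclic diene lactone (ring A with C14=C15 and C16=C17, ring B, δ-lactone C7(=O)–O–C19; C8–H and C9–H cis; on ring B, C9–H, the C10 methyl and C12–H on one face and C8, C11–OSiEt3 and the C12 methyl on the other)
Conditions: [Rh(cod)2]BF4 (10 mol %), (R)-H8-BINAP (10 mol %), H2 (activation) then Ar, CH2Cl2 (0.005 M), 25 → 40 °C
Reagents that add atoms: none
Why: The cationic monovalent rhodium bisphosphine complex binds the terminal alkyne and the Z-enoate and undergoes oxidative cyclisation to a rhodacyclopentene, which forms C9–C14 and closes ring B; the tethered internal alkyne then inserts into the Rh–C15 bond (C15–C16), and reductive elimination forms C8–C17, closing ring A and, through the ester tether in its s-cis form, the six-membered lactone. The closest known reaction type is the rhodium-catalysed intramolecular [2+2+2] cycloisomerisation of yne–ene–yne substrates to fused cyclohexa-1,3-dienes. C9 is controlled by the C10 stereocentre: allylic 1,3-strain with the Z ester carbon holds C10–H in the alkene plane, so the C11–C14 arm reaches the alkene face anti to the C10 methyl through a chair in which the C10 methyl and the C11 silyloxy group are equatorial, and the ligand is chosen to reinforce that face. C8 follows stereospecifically from the Z-alkene, because both new bonds form on the rhodium-bound face, which gives the cis C8–H and C9–H. The regiochemistry (methyl-bearing C16 to C15) is fixed by the tether, and high dilution should secure cyclisation over alkyne oligomerisation.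

Step 13
Reactants: 21 tricyclic diene lactone
Product: 23 tricyclic methyl acetal with free C11 hydroxyl (C7 bears OMe in place of the lactone carbonyl; other centres as in 21), via silyl lactol 22 (not isolated)
Conditions: i-Bu2AlH, CH2Cl2, −78 °C; then crude lactol, MeOH, camphorsulfonic acid (10 mol %), 0 °C → rt
Reagents that add atoms: methanol, CO
Why: Partial hydride reduction of the δ-lactone followed by acid-catalysed acetalisation through the oxocarbenium ion masks C7 as a base-stable acetal (anomeric mixture of no consequence) and removes the triethylsilyl ether in the same operation.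

Step 14
Reactants: 23 tricyclic methyl acetal with free C11 hydroxyl
Product: 24 C11 ketone of the tricyclic acetal (C10 methyl trans to C8, C12 methyl cis to C8)
Conditions: Dess–Martin periodinane, NaHCO3, CH2Cl2, 0 °C → rt
Reagents that add atoms: none
Why: Dess–Martin oxidation of the secondary alcohol under buffered conditions should give the ketone without enolisation.

Step 15
Reactants: 24 C11 ketone of the tricyclic acetal
Product: 27 all-cis C11 alcohol of the tricyclic acetal (C9–H, C10–H, C11–H and C12–H on one face of ring B; both methyls and the hydroxyl on the face of C8), via lithium enolate 25 (not isolated), via C10-inverted ketone 26 (not isolated)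
Conditions: LiN(i-Pr)2, THF, −78 °C; 2,6-di-tert-butyl-4-methylphenol, −78 °C; then LiAlH4, −78 °C
Reagents that add atoms: none
Why: Kinetic enolate protonation followed by hydride reduction: the amide should remove the axial C10–H (C12–H is equatorial and poorly aligned with the carbonyl), the enolate should take its proton on the face opposite the pseudoaxial C12 methyl and the C7 acetal bridge, which inverts C10, and immediate reduction from the same open face stores both α-centres at the alcohol level (the C11 configuration is immaterial, since it is oxidised in step 26).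

Step 16
Reactants: 27 all-cis C11 alcohol of the tricyclic acetal
Product: 28 tricyclic lactol (C7–OH in place of C7–OMe)
Conditions: pyridinium p-toluenesulfonate, acetone/H2O, 50 °C
Reagents that add atoms: water, O
Why: Acid-catalysed hydrolysis of the mixed acetal releases the lactol, the masked C7 aldehyde, under conditions too mild to affect the diene.

Step 17
Reactants: 28 tricyclic lactol; 29 ethyl 2-(triphenylphosphoranylidene)propanoate
Product: 30 ethyl (E)-enoate diol (ring A and ring B bicycle with C8–CH=C(CH3)–CO2Et, free C11 and C19 hydroxyls)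
Conditions: toluene, 80 °C
Reagents that add atoms: none
Why: Wittig olefination of the lactol through its open hydroxy aldehyde with a stabilised ylide should give the E trisubstituted C6=C7 alkene under neutral conditions that spare C8.

Step 18
Reactants: 30 ethyl (E)-enoate diol
Product: 31 allylic alcohol triol (C5 hydroxymethyl)
Conditions: i-Bu2AlH (excess), CH2Cl2, −78 °C
Reagents that add atoms: none
Why: Aluminium hydride reduction of the conjugated ester gives the allylic alcohol by 1,2-addition; no other reducible group is present.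

Step 19
Reactants: 31 allylic alcohol triol
Product: 32 (E)-enal diol (C5 aldehyde)
Conditions: TEMPO (10 mol %), PhI(OAc)2, CH2Cl2, 0 °C → rt
Reagents that add atoms: none
Why: Nitroxyl-catalysed oxidation is selective for the primary allylic alcohol over the two secondary alcohols and does not touch the diene.

Step 20
Reactants: 32 (E)-enal diol; 29 ethyl 2-(triphenylphosphoranylidene)propanoate
Product: 33 ethyl (2E,4E)-2,4-dimethyldienoate diol (C3 ester)
Conditions: toluene, 90 °C
Reagents that add atoms: none
Why: A second Wittig reaction with the stabilised ylide should give the E C4=C5 alkene.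

Step 21
Reactants: 33 ethyl (2E,4E)-2,4-dimethyldienoate diol
Product: 34 (2E,4E)-dienol triol (C3 hydroxymethyl)
Conditions: i-Bu2AlH (excess), CH2Cl2, −78 °C
Reagents that add atoms: none
Why: Aluminium hydride reduction of the dienoate gives the allylic alcohol needed to direct the epoxidation.

Step 22
Reactants: 34 (2E,4E)-dienol triol
Product: 35 (4S,5S)-epoxy triol (C4–C5 epoxide, C3 hydroxymethyl)
Conditions: Ti(Oi-Pr)4 (20 mol %), L-(+)-diethyl tartrate (24 mol %), t-BuOOH, 4 Å molecular sieves, CH2Cl2, −25 °C
Reagents that add atoms: tert-butyl hydroperoxide, CC(C)(C)OO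
Why: Sharpless asymmetric epoxidation: only the alkene of the allylic alcohol is epoxidised, and the L-(+)-tartrate delivers oxygen under reagent control to set C4 and C5 as S,S.

Step 23
Reactants: 35 (4S,5S)-epoxy triol
Product: 36 epoxy aldehyde diol (C3 aldehyde)
Conditions: TEMPO (10 mol %), PhI(OAc)2, CH2Cl2, 0 °C
Reagents that add atoms: none
Why: Nitroxyl-catalysed oxidation again takes only the primary alcohol; the α-carbon C4 is quaternary, so the epoxy aldehyde cannot epimerise.

Step 24
Reactants: 36 epoxy aldehyde diol; 37 methyl (triphenylphosphoranylidene)acetate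
Product: 38 methyl (E)-epoxy enoate diol
Conditions: CH2Cl2, rt
Reagents that add atoms: none
Why: Wittig olefination with the stabilised ylide should give the E C2=C3 enoate under neutral conditions that leave the vinyl epoxide intact.

Step 25
Reactants: 38 methyl (E)-epoxy enoate diol
Product: 39 epoxy enoic acid diol
Conditions: LiOH, THF/H2O, 0 °C; pH 5 NaH2PO4 work-up
Reagents that add atoms: lithium hydroxide, [Li+].[OH-]
Why: Saponification is done while C11 and C19 are still alcohols, so no base-labile ketone or epimerisable α-centre is present.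

Step 26
Reactants: 39 epoxy enoic acid diol
Product: 40 CNP0214881.1
Conditions: Dess–Martin periodinane (3 equiv), NaHCO3, CH2Cl2, 0 °C
Reagents that add atoms: none
Why: Dess–Martin oxidation of both secondary alcohols as the last step unveils the C11 and C19 ketones under buffered conditions, so the epimerisable C10 and C12 centres and the β,γ-unsaturated ketone never meet base.

Compound list
1 | (R)-4-benzyl-3-propionyloxazolidin-2-one | CCC(=O)N1C(=O)OC[C@H]1Cc2ccccc2 | starting material
2 | propargyl bromide | C#CCBr | starting material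
3 | sodium Z-enolate of 1 | C/C=C(\O[Na])N1C(=O)OC[C@H]1Cc2ccccc2 | intermediate
4 | (R)-4-benzyl-3-[(S)-2-methylpent-4-ynoyl]oxazolidin-2-one | C#CC[C@H](C)C(=O)N1C(=O)OC[C@H]1Cc2ccccc2 | intermediate
5 | (S)-2-methylpent-4-yn-1-ol | C#CC[C@H](C)CO | intermediate
6 | (S)-2-methylpent-4-ynal | C#CC[C@H](C)C=O | intermediate
7 | Z-dibutylboron enolate of 1 | C/C=C(\OB(CCCC)CCCC)N1C(=O)OC[C@H]1Cc2ccccc2 | intermediate
8 | (R)-4-benzyl-3-[(2R,3S,4S)-3-hydroxy-2,4-dimethylhept-6-ynoyl]oxazolidin-2-one | C#CC[C@H](C)[C@H](O)[C@@H](C)C(=O)N1C(=O)OC[C@H]1Cc2ccccc2 | intermediate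
9 | (2R,3S,4S)-3-hydroxy-N-methoxy-N,2,4-trimethylhept-6-ynamide | C#CC[C@H](C)[C@H](O)[C@@H](C)C(=O)N(C)OC | intermediate
10 | (2R,3S,4S)-N-methoxy-N,2,4-trimethyl-3-(triethylsilyloxy)hept-6-ynamide | C#CC[C@H](C)[C@H](O[Si](CC)(CC)CC)[C@@H](C)C(=O)N(C)OC | intermediate
11 | (2R,3S,4S)-2,4-dimethyl-3-(triethylsilyloxy)hept-6-ynal | C#CC[C@H](C)[C@H](O[Si](CC)(CC)CC)[C@@H](C)C=O | intermediate
12 | propyne | CC#C | starting material
13 | (S)-propylene oxide | C[C@H]1CO1 | starting material
14 | 1-propynyllithium | CC#C[Li] | intermediate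
15 | (S)-hex-4-yn-2-ol | C[C@H](O)CC#CC | intermediate
16 | bromoacetyl bromide | BrCC(=O)Br | starting material
17 | (S)-hex-4-yn-2-yl bromoacetate | BrCC(=O)O[C@@H](C)CC#CC | intermediate
18 | (S)-hex-4-yn-2-yl 2-(diphenoxyphosphoryl)acetate | O=C(CP(=O)(Oc1ccccc1)Oc1ccccc1)O[C@@H](C)CC#CC | intermediate
19 | sodium salt of phosphonate 18 | [Na+].O=C([CH-]P(=O)(Oc1ccccc1)Oc1ccccc1)O[C@@H](C)CC#CC | intermediate
20 | (S)-hex-4-yn-2-yl (2Z,4S,5S,6S)-4,6-dimethyl-5-(triethylsilyloxy)non-2-en-8-ynoate (enediyne precursor) | C#CC[C@H](C)[C@H](O[Si](CC)(CC)CC)[C@@H](C)/C=C\C(=O)O[C@@H](C)CC#CC | intermediate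
21 | tricyclic diene lactone (rings A and B, C7–O–C19 lactone, C11–OSiEt3, C10 methyl trans to C8) | C[C@H]3CC1=C(C)C=C2C[C@H](C)[C@H](O[Si](CC)(CC)CC)[C@@H](C)[C@@H]2[C@@H]1C(=O)O3 | intermediate
22 | silyl lactol (C7–OH, anomeric mixture) | C[C@H]3CC1=C(C)C=C2C[C@H](C)[C@H](O[Si](CC)(CC)CC)[C@@H](C)[C@@H]2[C@@H]1C(O)O3 | intermediate
23 | tricyclic methyl acetal with free C11 hydroxyl (anomeric mixture) | C[C@H]3CC1=C(C)C=C2C[C@H](C)[C@H](O)[C@@H](C)[C@@H]2[C@@H]1C(OC)O3 | intermediate
24 | C11 ketone of the tricyclic acetal (C10 methyl trans to C8) | C[C@H]3CC1=C(C)C=C2C[C@H](C)C(=O)[C@@H](C)[C@@H]2[C@@H]1C(OC)O3 | intermediate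
25 | lithium C10–C11 enolate of 24 | C[C@H]3CC1=C(C)C=C2C[C@H](C)C(O[Li])=C(C)[C@@H]2[C@@H]1C(OC)O3 | intermediate
26 | C10-inverted ketone (C10 and C12 methyls cis to C8) | C[C@H]3CC1=C(C)C=C2C[C@H](C)C(=O)[C@H](C)[C@@H]2[C@@H]1C(OC)O3 | intermediate
27 | all-cis C11 alcohol of the tricyclic acetal | C[C@H]3CC1=C(C)C=C2C[C@H](C)[C@H](O)[C@H](C)[C@@H]2[C@@H]1C(OC)O3 | intermediate
28 | tricyclic lactol (anomeric mixture) | C[C@H]3CC1=C(C)C=C2C[C@H](C)[C@H](O)[C@H](C)[C@@H]2[C@@H]1C(O)O3 | intermediate
29 | ethyl 2-(triphenylphosphoranylidene)propanoate | CCOC(=O)C(C)=P(c1ccccc1)(c1ccccc1)c1ccccc1 | starting material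
30 | ethyl (E)-enoate diol (C5 ester, C11 and C19 hydroxyls) | C[C@H](O)CC1=C(C)C=C2C[C@H](C)[C@H](O)[C@H](C)[C@@H]2[C@@H]1/C=C(\C)C(=O)OCC | intermediate
31 | allylic alcohol triol | C[C@H](O)CC1=C(C)C=C2C[C@H](C)[C@H](O)[C@H](C)[C@@H]2[C@@H]1/C=C(\C)CO | intermediate
32 | (E)-enal diol | C[C@H](O)CC1=C(C)C=C2C[C@H](C)[C@H](O)[C@H](C)[C@@H]2[C@@H]1/C=C(\C)C=O | intermediate
33 | ethyl (2E,4E)-2,4-dimethyldienoate diol | C[C@H](O)CC1=C(C)C=C2C[C@H](C)[C@H](O)[C@H](C)[C@@H]2[C@@H]1/C=C(\C)/C=C(\C)C(=O)OCC | intermediate
34 | (2E,4E)-dienol triol | C[C@H](O)CC1=C(C)C=C2C[C@H](C)[C@H](O)[C@H](C)[C@@H]2[C@@H]1/C=C(\C)/C=C(\C)CO | intermediate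
35 | (4S,5S)-epoxy triol | C[C@H](O)CC1=C(C)C=C2C[C@H](C)[C@H](O)[C@H](C)[C@@H]2[C@@H]1/C=C(\C)[C@@H]1O[C@@]1(C)CO | intermediate
36 | epoxy aldehyde diol | C[C@H](O)CC1=C(C)C=C2C[C@H](C)[C@H](O)[C@H](C)[C@@H]2[C@@H]1/C=C(\C)[C@@H]1O[C@@]1(C)C=O | intermediate
37 | methyl (triphenylphosphoranylidene)acetate | COC(=O)C=P(c1ccccc1)(c1ccccc1)c1ccccc1 | starting material
38 | methyl (E)-epoxy enoate diol | C[C@H](O)CC1=C(C)C=C2C[C@H](C)[C@H](O)[C@H](C)[C@@H]2[C@@H]1/C=C(\C)[C@@H]1O[C@@]1(C)/C=C/C(=O)OC | intermediate
39 | epoxy enoic acid diol | C[C@H](O)CC1=C(C)C=C2C[C@H](C)[C@H](O)[C@H](C)[C@@H]2[C@@H]1/C=C(\C)[C@@H]1O[C@@]1(C)/C=C/C(=O)O | intermediate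
40 | CNP0214881.1 | CC(=O)CC1=C(C)C=C2C[C@H](C)C(=O)[C@H](C)[C@@H]2[C@@H]1/C=C(\C)[C@@H]1O[C@@]1(C)/C=C/C(=O)O | target

Total step count: 26. Longest linear sequence: 23 steps (steps 1 to 7 and 11 to 26); steps 8 to 10 form the side branch.

Steps most likely to fail

Step 12. The ester tether may not reach the s-cis geometry needed for lactone closure. The first rhodacycle would then be diverted into alkyne oligomerisation or β-hydride elimination to an open triene, or the diene may be dehydrogenated to the arene. The fallback sets out from 20: stoichiometric CpCo(CO)2 in degassed toluene under irradiation at reflux should form the same three bonds on cobalt and hold the product as the cyclopentadienylcobalt η4-diene complex F1, which cannot aromatise. Oxidative decomplexation with CuCl2·2H2O and Et3N in MeCN at 0 °C would then release the free diene and come back to the route at 21.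

Step 15. Proton removal may occur at C12 instead of C10, or the proton may return on the hindered face, so that C10 is not inverted or C12 is scrambled. The fallback sets out from 24: silylation under equilibrating conditions (Me3SiOTf, Et3N, CH2Cl2) and chromatographic separation should give the C10–C11 trimethylsilyl enol ether F2, its regioisomer being hydrolysed back to 24 and recycled. MeLi in THF regenerates the single lithium enolate 25 from F2, and protonation and LiAlH4 reduction as before come back to the route at 27.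

Step 22. The two free secondary hydroxyls may sequester the titanium tartrate, and the Lewis acid may open the vinyl epoxide at allylic C5. The fallback sets out from 33: both secondary hydroxyls are silylated (Et3SiOTf, 2,6-lutidine) to the bis(triethylsilyl) dienoate F3, and i-Bu2AlH gives the bis(triethylsilyl) dienol F4. Vanadium-catalysed allylic alcohol epoxidation (VO(Oi-Pr)3, a chiral bishydroxamic acid ligand chosen for the 4S,5S epoxide, cumene hydroperoxide, toluene, 0 °C), which is not Lewis acidic toward the product, should give the bis(triethylsilyl) epoxy alcohol F5. Bu4NF buffered with AcOH removes both silyl groups and comes back to the route at 35.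

Further compounds
F1 | step 12 | cyclopentadienylcobalt η4-diene complex of lactone 21 | C[C@H]3CC1=C(C)C=C2C[C@H](C)[C@H](O[Si](CC)(CC)CC)[C@@H](C)[C@@H]2[C@@H]1C(=O)O3.[Co+].c1cc[cH-]c1
F2 | step 15 | C10–C11 trimethylsilyl enol ether of ketone 24 | C[C@H]3CC1=C(C)C=C2C[C@H](C)C(O[Si](C)(C)C)=C(C)[C@@H]2[C@@H]1C(OC)O3
F3 | step 22 | bis(triethylsilyl) ether of dienoate 33 | C[C@H](O[Si](CC)(CC)CC)CC1=C(C)C=C2C[C@H](C)[C@H](O[Si](CC)(CC)CC)[C@H](C)[C@@H]2[C@@H]1/C=C(\C)/C=C(\C)C(=O)OCC
F4 | step 22 | bis(triethylsilyl) dienol | C[C@H](O[Si](CC)(CC)CC)CC1=C(C)C=C2C[C@H](C)[C@H](O[Si](CC)(CC)CC)[C@H](C)[C@@H]2[C@@H]1/C=C(\C)/C=C(\C)CO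
F5 | step 22 | bis(triethylsilyl) (4S,5S)-epoxy alcohol | C[C@H](O[Si](CC)(CC)CC)CC1=C(C)C=C2C[C@H](C)[C@H](O[Si](CC)(CC)CC)[C@H](C)[C@@H]2[C@@H]1/C=C(\C)[C@@H]1O[C@@]1(C)CO
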